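**Strategy.** The ten-membered carbocycle is disconnected at C9–C10 (ring atoms numbered C1 = lactone O–CH, round to C10 = ring-fusion CH; C11–C13 = lactone α-carbon, carbonyl and methylene). The route exploits the fact that C10 is the β-carbon of a butenolide (O–C1–C10=C11–C12) whose α-carbon C11 carries C13. A thirteen-membered ring sulfide C9–S–C13, S-methylated and deprotonated next to the C8 ketone, undergoes a [2,3] shift that forms C9–C10, releases the C11=C13 methylene and contracts the thia-macrocycle to the cis-fused ten-membered methylene lactone in one operation. The precursor is that bicyclic sulfide, already bearing the isovalerate and both ring olefins.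

Key step: step 17

**Remarks**
- Numbering: C1 (lactone O–CH), C2=C3 (C3 bears C15H2O–isovaleryl), C4, C5, C6=C7 (C7 bears CH3), C8 (CH–OAc), C9, C10 (ring-fusion CH), C11 (lactone α-carbon, bears C13), C12 (C=O).
- Target stereochemistry: 1R, 8S, 10R; lactone cis-fused (H1 and H10 syn); C1 and C15 cis across C2=C3 (ring-trans); C6=C7 Z (ring-cis). Compounds 27 and 30 are drawn to match. TBS = tert-butyldimethylsilyl, TES = triethylsilyl, rt = room temperature.
- Design points for the precursor:
  - C1, the only stereocentre the key step can read, is set by a reagent-controlled ketone reduction (step 6).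
  - C1 and C15 are differentiated from the start by carbocupration of a 4-silyloxy-2-ynoate rather than a symmetrical alkyne diester.
  - The sulfide is closed with nucleophilic sulfur on C9 and the primary allylic bromide C13 as electrophile, and the butenolide never meets a base stronger than carbonate, because H1 is a doubly activated γ-hydrogen.
  - S-methylation and ylide formation are separate operations with one equivalent of MeOTf, so the methyl sulfide of 30 is not alkylated again.
- Assumption: C9–H of sulfonium salt 28 is taken to be far more acidic than C1–H, so that K2CO3 deprotonates C9 only.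

**Route**

Step 1
Reactants: 1 3-bromopropan-1-ol
Product: 2 (3-bromopropoxy)triethylsilane
Conditions: TESCl, imidazole, CH2Cl2, 0 °C → rt
Reagents that add atoms: chlorotriethylsilane, CC[Si](Cl)(CC)CC
Why: Routine O-silylation of a primary alcohol; the TES ether is chosen because a primary TES ether can later be oxidised directly under Swern conditions while TBS ethers stay in place.

Step 2
Reactants: 3 tert-butyldimethyl(prop-2-yn-1-yloxy)silane
Product: 5 methyl 4-[(tert-butyldimethylsilyl)oxy]but-2-ynoate, via lithium acetylide 4 (not isolated)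
Conditions: n-BuLi, THF, −78 °C; ClCO2Me, −78 → 0 °C
Reagents that add atoms: methyl chloroformate, COC(=O)Cl
Why: Deprotonation of a terminal alkyne and C-acylation of the lithium acetylide with a chloroformate is the standard entry to 2-ynoates and gives C1–C2≡C3–C15 with C15 already distinguished as a silyl ether.

Step 3
Reactants: 2 (3-bromopropoxy)triethylsilane; 5 methyl 4-[(tert-butyldimethylsilyl)oxy]but-2-ynoate
Product: 8 methyl (2Z)-3-{[(tert-butyldimethylsilyl)oxy]methyl}-6-[(triethylsilyl)oxy]hex-2-enoate, via Grignard reagent 6 (not isolated), via alkylcopper reagent 7 (not isolated)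
Conditions: 2, Mg, THF, rt; CuBr·SMe2, THF, −45 °C; 5, −78 °C; sat. aq NH4Cl, −78 °C
Reagents that add atoms: none
Why: syn-Carbocupration of a 2-ynoate followed by cold protonation is stereospecific, so the new C3–C4 bond ends up cis to H2 and C1 cis to C15 (the ring-trans C2=C3 geometry); −78 °C throughout prevents geometric equilibration before the quench.

Step 4
Reactants: 8 methyl (2Z)-3-{[(tert-butyldimethylsilyl)oxy]methyl}-6-[(triethylsilyl)oxy]hex-2-enoate
Product: 9 (2Z)-3-{[(tert-butyldimethylsilyl)oxy]methyl}-N-methoxy-N-methyl-6-[(triethylsilyl)oxy]hex-2-enamide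
Conditions: MeNHOMe·HCl, i-PrMgCl, THF, −20 → 0 °C
Reagents that add atoms: N,O-dimethylhydroxylamine hydrochloride, CNOC.Cl
Why: Weinreb amide formation by aminolysis of the ester with the chloromagnesium amide of N,O-dimethylhydroxylamine; the silyl ethers are inert and the β,β-disubstituted double bond does not accept the amide in a conjugate sense.

Step 5
Reactants: 9 (2Z)-3-{[(tert-butyldimethylsilyl)oxy]methyl}-N-methoxy-N-methyl-6-[(triethylsilyl)oxy]hex-2-enamide; 10 vinylmagnesium bromide
Product: 11 (4Z)-5-{[(tert-butyldimethylsilyl)oxy]methyl}-8-[(triethylsilyl)oxy]octa-1,4-dien-3-one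
Conditions: THF, −20 → 0 °C; inverse quench into cold aq NH4Cl
Reagents that add atoms: none
Why: Weinreb ketone synthesis, in which the ketone is unmasked only at work-up so that a single vinyl group (C10 plus the carbon later lost as ethene) is added; the inverse buffered quench keeps the liberated amine from adding to the vinyl ketone.

Step 6
Reactants: 11 (4Z)-5-{[(tert-butyldimethylsilyl)oxy]methyl}-8-[(triethylsilyl)oxy]octa-1,4-dien-3-one
Product: 12 (3S,4Z)-5-{[(tert-butyldimethylsilyl)oxy]methyl}-8-[(triethylsilyl)oxy]octa-1,4-dien-3-ol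
Conditions: (R)-2-methyl-CBS-oxazaborolidine (0.5 equiv), catecholborane, toluene, −78 °C
Reagents that add atoms: none
Why: Corey–Bakshi–Shibata reduction, in which the trisubstituted (Z)-alkenyl flank with its cis CH2OTBS group should act as the large substituent and the bare vinyl group as the small one, so that the (R)-catalyst gives the (S)-carbinol, which is the C1 configuration of the target (the descriptor becomes R once C1 is part of the lactone); catecholborane at −78 °C favours 1,2- over 1,4-reduction.

Step 7
Reactants: 12 (3S,4Z)-5-{[(tert-butyldimethylsilyl)oxy]methyl}-8-[(triethylsilyl)oxy]octa-1,4-dien-3-ol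
Product: 13 (3S,4Z)-3-[(tert-butyldimethylsilyl)oxy]-5-{[(tert-butyldimethylsilyl)oxy]methyl}-8-[(triethylsilyl)oxy]octa-1,4-diene
Conditions: TBSCl, imidazole, DMF, rt
Reagents that add atoms: tert-butyldimethylsilyl chloride, CC(C)(C)[Si](C)(C)Cl
Why: O-Silylation under mildly basic conditions protects C1–OH for the organometallic steps ahead without any risk of ionising the doubly allylic position.

Step 8
Reactants: 13 (3S,4Z)-3-[(tert-butyldimethylsilyl)oxy]-5-{[(tert-butyldimethylsilyl)oxy]methyl}-8-[(triethylsilyl)oxy]octa-1,4-diene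
Product: 14 (4Z,6S)-6-[(tert-butyldimethylsilyl)oxy]-4-{[(tert-butyldimethylsilyl)oxy]methyl}octa-4,7-dienal
Conditions: (COCl)2, DMSO, CH2Cl2, −78 → −40 °C; Et3N, −78 → 0 °C
Reagents that add atoms: none
Why: Swern oxidation applied directly to a primary TES ether, which is cleaved by the chlorodimethylsulfonium reagent and oxidised in the same flask while the primary and secondary TBS ethers are inert, so C6 is unmasked as the aldehyde in one operation.

Step 9
Reactants: 14 (4Z,6S)-6-[(tert-butyldimethylsilyl)oxy]-4-{[(tert-butyldimethylsilyl)oxy]methyl}octa-4,7-dienal; 15 methyl 2-[bis(2,2,2-trifluoroethoxy)phosphoryl]propanoate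
Product: 17 methyl (2Z,6Z,8S)-8-[(tert-butyldimethylsilyl)oxy]-6-{[(tert-butyldimethylsilyl)oxy]methyl}-2-methyldeca-2,6,9-trienoate, via potassium phosphonate 16 (not isolated)
Conditions: 15, KHMDS, 18-crown-6, THF, −78 °C; then 14, −78 °C
Reagents that add atoms: none
Why: Still–Gennari olefination, in which the electron-poor trifluoroethyl phosphonate with a dissociated potassium counter-ion eliminates fast and irreversibly after addition and so should give the (Z)-2-methyl-2-enoate, the ring-cis C6=C7 geometry.

Step 10
Reactants: 17 methyl (2Z,6Z,8S)-8-[(tert-butyldimethylsilyl)oxy]-6-{[(tert-butyldimethylsilyl)oxy]methyl}-2-methyldeca-2,6,9-trienoate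
Product: 18 (3Z,7Z,9S)-9-[(tert-butyldimethylsilyl)oxy]-7-{[(tert-butyldimethylsilyl)oxy]methyl}-1-chloro-3-methylundeca-3,7,10-trien-2-one
Conditions: ICH2Cl, MeLi·LiBr, THF, −78 °C; AcOH, −78 °C
Reagents that add atoms: chloroiodomethane, ClCI
Why: Homologation of an ester with chloromethyllithium generated in the presence of the substrate: the carbenoid adds once to the ester carbonyl at −78 °C and the ketone is released only on the cold acidic quench, so the α-chloromethyl ketone (C8=O, C9–Cl) should form without over-addition or loss of the (Z)-geometry.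

Step 11
Reactants: 18 (3Z,7Z,9S)-9-[(tert-butyldimethylsilyl)oxy]-7-{[(tert-butyldimethylsilyl)oxy]methyl}-1-chloro-3-methylundeca-3,7,10-trien-2-one
Product: 19 S-[(3Z,7Z,9S)-9-[(tert-butyldimethylsilyl)oxy]-7-{[(tert-butyldimethylsilyl)oxy]methyl}-3-methyl-2-oxoundeca-3,7,10-trien-1-yl] ethanethioate
Conditions: KSAc, DMF, 0 °C
Reagents that add atoms: potassium thioacetate, CC(=O)[S-].[K+]
Why: SN2 displacement of an α-chloro ketone by thioacetate is fast and clean and places the ring sulfur on C9 in a form that is inert to the desilylation, acylations and metathesis that follow.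

Step 12
Reactants: 19 S-[(3Z,7Z,9S)-9-[(tert-butyldimethylsilyl)oxy]-7-{[(tert-butyldimethylsilyl)oxy]methyl}-3-methyl-2-oxoundeca-3,7,10-trien-1-yl] ethanethioate
Product: 20 S-[(3Z,7Z,9S)-9-hydroxy-7-(hydroxymethyl)-3-methyl-2-oxoundeca-3,7,10-trien-1-yl] ethanethioate
Conditions: HF·pyridine, pyridine, THF, 0 °C → rt
Reagents that add atoms: none
Why: Buffered fluoride-mediated desilylation removes both TBS groups under mildly acidic, non-nucleophilic conditions that leave the thioester, the (Z)-enone and the doubly allylic C1 carbinol untouched.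

Step 13
Reactants: 20 S-[(3Z,7Z,9S)-9-hydroxy-7-(hydroxymethyl)-3-methyl-2-oxoundeca-3,7,10-trien-1-yl] ethanethioate; 21 isovaleryl chloride
Product: 22 (2Z,4S)-2-[(3Z)-6-(acetylsulfanyl)-4-methyl-5-oxohex-3-en-1-yl]-4-hydroxyhexa-2,5-dien-1-yl 3-methylbutanoate
Conditions: 2,4,6-collidine, CH2Cl2, −78 → −40 °C
Reagents that add atoms: none
Why: Selective acylation with an acid chloride and a hindered pyridine base at low temperature, which discriminates strongly between the unhindered primary allylic C15 hydroxyl and the secondary, doubly allylic C1 hydroxyl, so the isovalerate should go to C15 only.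

Step 14
Reactants: 22 (2Z,4S)-2-[(3Z)-6-(acetylsulfanyl)-4-methyl-5-oxohex-3-en-1-yl]-4-hydroxyhexa-2,5-dien-1-yl 3-methylbutanoate; 23 2-(bromomethyl)acrylic acid
Product: 24 (2Z,4S)-2-[(3Z)-6-(acetylsulfanyl)-4-methyl-5-oxohex-3-en-1-yl]-4-{[2-(bromomethyl)prop-2-enoyl]oxy}hexa-2,5-dien-1-yl 3-methylbutanoate
Conditions: DIC, DMAP (10 mol%), CH2Cl2, 0 °C
Reagents that add atoms: none
Why: Steglich esterification of the remaining C1 alcohol proceeds with retention at C1; low temperature and a small amount of DMAP limit quaternisation of the catalyst by the allylic bromide.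

Step 15
Reactants: 24 (2Z,4S)-2-[(3Z)-6-(acetylsulfanyl)-4-methyl-5-oxohex-3-en-1-yl]-4-{[2-(bromomethyl)prop-2-enoyl]oxy}hexa-2,5-dien-1-yl 3-methylbutanoate
Product: 25 (2Z)-2-[(3Z)-6-(acetylsulfanyl)-4-methyl-5-oxohex-3-en-1-yl]-3-[(2R)-4-(bromomethyl)-5-oxo-2,5-dihydrofuran-2-yl]prop-2-en-1-yl 3-methylbutanoate
Conditions: second-generation Hoveyda–Grubbs catalyst (10 mol%), 1,4-benzoquinone (10 mol%), toluene, 70 °C, 2 mM
Reagents that add atoms: none
Why: Ring-closing metathesis of an α-substituted acrylate of a secondary allylic alcohol is an established route to α-substituted butenolides: the ruthenium carbene loads on the monosubstituted C1 vinyl group and closes the five-membered ring onto C11 with loss of ethene, the two trisubstituted olefins being too hindered to compete and C1 staying untouched.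

Step 16
Reactants: 25 (2Z)-2-[(3Z)-6-(acetylsulfanyl)-4-methyl-5-oxohex-3-en-1-yl]-3-[(2R)-4-(bromomethyl)-5-oxo-2,5-dihydrofuran-2-yl]prop-2-en-1-yl 3-methylbutanoate
Product: 27 thirteen-membered allylic sulfide (1R; C2=C3 ring-trans; 6Z), via thiol 26 (not isolated)
Conditions: K2CO3, degassed MeOH/THF (1:4), 0 °C, syringe-pump addition to 1 mM
Reagents that add atoms: none
Why: One-pot thioacetate methanolysis and intramolecular SN2 thioether formation under high dilution: thiol 26 is released as its weakly basic thiolate and should close the ring at the primary allylic bromide C13 rather than at the hindered, C1-flanked C10, while the short exposure at 0 °C is meant to spare the acidic C1–H.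

Step 17
Reactants: 27 thirteen-membered allylic sulfide (1R; C2=C3 ring-trans; 6Z)
Product: 30 9-(methylsulfanyl)-8-oxo ten-membered cis-fused α-methylene lactone (1R,10R; C9 epimers), via sulfonium triflate 28 (not isolated), via sulfonium ylide 29 (not isolated)
Conditions: MeOTf (1.05 equiv), CH2Cl2, −20 → 0 °C; then powdered K2CO3, MeCN, 0 °C → rt
Reagents that add atoms: methyl trifluoromethanesulfonate, COS(=O)(=O)C(F)(F)F
Why: MeOTf alkylates the ring sulfur of 27 to give sulfonium salt 28, and K2CO3 then removes a C9 proton, acidified by both the C8 carbonyl and the sulfonium centre, to give the stabilised ylide 29, whose carbanion bonds suprafacially to C10 through a five-membered envelope (C9–S–C13–C11=C10) while S–C13 breaks and C11=C13 forms. The closest known reaction type is the [2,3]-sigmatropic ring contraction of cyclic allylic sulfonium ylides stabilised by a carbonyl group; here the allyl unit is the α-(thiomethyl)butenolide, so the shift is polarity-matched, with nucleophilic C9 meeting the electrophilic β-carbon C10. The ten-membered carbocycle C1–C10 is closed by ring contraction, S, C13 and C11 being excised from the thirteen-membered ring path, and the butenolide becomes the α-methylene-γ-butyrolactone in the same event. The new stereocentre C10 is controlled by C1: the bridge leaves C1 through C2 on the face opposite H1, so sulfur and C9 are expected to sit over that face of the planar butenolide and to deliver C9 syn to C2, which gives the cis ring fusion (10R), while C9 forms as an epimer mixture that is erased in step 18. The step needs proton removal at C9 and not at the γ-position C1, which would lead to 1,4-elimination of the sulfonium group; the large acidity gap, the weak heterogeneous base and the two-stage protocol with one equivalent of MeOTf secure this. The facial preference inside this particular bicycle is the untested element and the main risk of the route.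

Step 18
Reactants: 30 9-(methylsulfanyl)-8-oxo ten-membered cis-fused α-methylene lactone (1R,10R; C9 epimers)
Product: 31 8-oxo ten-membered cis-fused α-methylene lactone (1R,10R)
Conditions: Zn dust, AcOH/THF (1:4), rt
Reagents that add atoms: none
Why: Reductive desulfurisation of an α-alkylthio ketone by zinc in acetic acid cleaves the C9–S bond next to the carbonyl and leaves a C9 methylene, so both C9 epimers converge, and neither the conjugated lactone nor the isolated esters are reduced by zinc under these conditions.

Step 19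
Reactants: 31 8-oxo ten-membered cis-fused α-methylene lactone (1R,10R)
Product: 32 (1R,8S,10R)-8-hydroxy ten-membered cis-fused α-methylene lactone
Conditions: (R)-2-methyl-CBS-oxazaborolidine (1 equiv), catecholborane, toluene/CH2Cl2, −78 °C
Reagents that add atoms: none
Why: Corey–Bakshi–Shibata reduction, 1,2-selective for enones: with the α-methyl alkenyl carbon C7 as the large flank and the C9 methylene as the small one, the (R)-catalyst should give the (8S)-allylic alcohol under reagent control, which is preferred here because the facial bias of the ten-membered ring is unknown, and the α-methylene lactone, a conjugated ester, is not expected to be reduced by catecholborane at −78 °C.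

Step 20
Reactants: 32 (1R,8S,10R)-8-hydroxy ten-membered cis-fused α-methylene lactone
Product: 33 CNP0398030.1 (target; 1R,8S,10R)
Conditions: Ac2O, pyridine, DMAP (cat.), CH2Cl2, 0 °C
Reagents that add atoms: acetic anhydride, CC(=O)OC(C)=O
Why: O-Acetylation of the secondary allylic alcohol proceeds with retention at C8 and completes the target.

**Compound list**

1 | 3-bromopropan-1-ol | OCCCBr | starting material
2 | (3-bromopropoxy)triethylsilane | CC[Si](CC)(CC)OCCCBr | intermediate
3 | tert-butyldimethyl(prop-2-yn-1-yloxy)silane | C#CCO[Si](C)(C)C(C)(C)C | starting material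
4 | {3-[(tert-butyldimethylsilyl)oxy]prop-1-yn-1-yl}lithium (lithium acetylide) | [Li]C#CCO[Si](C)(C)C(C)(C)C | intermediate
5 | methyl 4-[(tert-butyldimethylsilyl)oxy]but-2-ynoate | COC(=O)C#CCO[Si](C)(C)C(C)(C)C | intermediate
6 | {3-[(triethylsilyl)oxy]propyl}magnesium bromide (Grignard reagent) | CC[Si](CC)(CC)OCCC[Mg]Br | intermediate
7 | {3-[(triethylsilyl)oxy]propyl}copper (alkylcopper reagent, monovalent copper, formed beside MgBr2) | CC[Si](CC)(CC)OCCC[Cu] | intermediate
8 | methyl (2Z)-3-{[(tert-butyldimethylsilyl)oxy]methyl}-6-[(triethylsilyl)oxy]hex-2-enoate | COC(=O)/C=C(\CO[Si](C)(C)C(C)(C)C)CCCO[Si](CC)(CC)CC | intermediate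
9 | (2Z)-3-{[(tert-butyldimethylsilyl)oxy]methyl}-N-methoxy-N-methyl-6-[(triethylsilyl)oxy]hex-2-enamide | CON(C)C(=O)/C=C(\CO[Si](C)(C)C(C)(C)C)CCCO[Si](CC)(CC)CC | intermediate
10 | vinylmagnesium bromide | C=C[Mg]Br | starting material
11 | (4Z)-5-{[(tert-butyldimethylsilyl)oxy]methyl}-8-[(triethylsilyl)oxy]octa-1,4-dien-3-one | C=CC(=O)/C=C(\CO[Si](C)(C)C(C)(C)C)CCCO[Si](CC)(CC)CC | intermediate
12 | (3S,4Z)-5-{[(tert-butyldimethylsilyl)oxy]methyl}-8-[(triethylsilyl)oxy]octa-1,4-dien-3-ol | C=C[C@H](O)/C=C(\CO[Si](C)(C)C(C)(C)C)CCCO[Si](CC)(CC)CC | intermediate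
13 | (3S,4Z)-3-[(tert-butyldimethylsilyl)oxy]-5-{[(tert-butyldimethylsilyl)oxy]methyl}-8-[(triethylsilyl)oxy]octa-1,4-diene | C=C[C@H](O[Si](C)(C)C(C)(C)C)/C=C(\CO[Si](C)(C)C(C)(C)C)CCCO[Si](CC)(CC)CC | intermediate
14 | (4Z,6S)-6-[(tert-butyldimethylsilyl)oxy]-4-{[(tert-butyldimethylsilyl)oxy]methyl}octa-4,7-dienal | C=C[C@H](O[Si](C)(C)C(C)(C)C)/C=C(\CO[Si](C)(C)C(C)(C)C)CCC=O | intermediate
15 | methyl 2-[bis(2,2,2-trifluoroethoxy)phosphoryl]propanoate | COC(=O)C(C)P(=O)(OCC(F)(F)F)OCC(F)(F)F | starting material
16 | potassium salt of 15 (phosphonate carbanion) | COC(=O)[C-](C)P(=O)(OCC(F)(F)F)OCC(F)(F)F.[K+] | intermediate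
17 | methyl (2Z,6Z,8S)-8-[(tert-butyldimethylsilyl)oxy]-6-{[(tert-butyldimethylsilyl)oxy]methyl}-2-methyldeca-2,6,9-trienoate | C=C[C@H](O[Si](C)(C)C(C)(C)C)/C=C(\CO[Si](C)(C)C(C)(C)C)CC/C=C(/C)C(=O)OC | intermediate
18 | (3Z,7Z,9S)-9-[(tert-butyldimethylsilyl)oxy]-7-{[(tert-butyldimethylsilyl)oxy]methyl}-1-chloro-3-methylundeca-3,7,10-trien-2-one | C=C[C@H](O[Si](C)(C)C(C)(C)C)/C=C(\CO[Si](C)(C)C(C)(C)C)CC/C=C(/C)C(=O)CCl | intermediate
19 | S-[(3Z,7Z,9S)-9-[(tert-butyldimethylsilyl)oxy]-7-{[(tert-butyldimethylsilyl)oxy]methyl}-3-methyl-2-oxoundeca-3,7,10-trien-1-yl] ethanethioate | C=C[C@H](O[Si](C)(C)C(C)(C)C)/C=C(\CO[Si](C)(C)C(C)(C)C)CC/C=C(/C)C(=O)CSC(C)=O | intermediate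
20 | S-[(3Z,7Z,9S)-9-hydroxy-7-(hydroxymethyl)-3-methyl-2-oxoundeca-3,7,10-trien-1-yl] ethanethioate | C=C[C@H](O)/C=C(\CO)CC/C=C(/C)C(=O)CSC(C)=O | intermediate
21 | isovaleryl chloride (3-methylbutanoyl chloride) | CC(C)CC(Cl)=O | starting material
22 | (2Z,4S)-2-[(3Z)-6-(acetylsulfanyl)-4-methyl-5-oxohex-3-en-1-yl]-4-hydroxyhexa-2,5-dien-1-yl 3-methylbutanoate | C=C[C@H](O)/C=C(\COC(=O)CC(C)C)CC/C=C(/C)C(=O)CSC(C)=O | intermediate
23 | 2-(bromomethyl)acrylic acid | C=C(CBr)C(=O)O | starting material
24 | (2Z,4S)-2-[(3Z)-6-(acetylsulfanyl)-4-methyl-5-oxohex-3-en-1-yl]-4-{[2-(bromomethyl)prop-2-enoyl]oxy}hexa-2,5-dien-1-yl 3-methylbutanoate | C=C[C@H](OC(=O)C(=C)CBr)/C=C(\COC(=O)CC(C)C)CC/C=C(/C)C(=O)CSC(C)=O | intermediate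
25 | (2Z)-2-[(3Z)-6-(acetylsulfanyl)-4-methyl-5-oxohex-3-en-1-yl]-3-[(2R)-4-(bromomethyl)-5-oxo-2,5-dihydrofuran-2-yl]prop-2-en-1-yl 3-methylbutanoate | O=C1O[C@H](/C=C(\COC(=O)CC(C)C)CC/C=C(/C)C(=O)CSC(C)=O)C=C1CBr | intermediate
26 | (2Z)-3-[(2R)-4-(bromomethyl)-5-oxo-2,5-dihydrofuran-2-yl]-2-[(3Z)-4-methyl-5-oxo-6-sulfanylhex-3-en-1-yl]prop-2-en-1-yl 3-methylbutanoate (thiol) | O=C1O[C@H](/C=C(\COC(=O)CC(C)C)CC/C=C(/C)C(=O)CS)C=C1CBr | intermediate
27 | thirteen-membered allylic sulfide: (1R)-butenolide O–C1–C10=C11–C12(=O) bridged from C1 to C11 by C2=C3(C15H2O-isovaleryl)–C4–C5–C6=C7(CH3)–C8(=O)–C9H2–S–C13H2; C1 and C15 cis on C2=C3, C6=C7 Z | O=C1O[C@@H]2/C=C(\COC(=O)CC(C)C)CC/C=C(/C)C(=O)CSCC1=C2 | intermediate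
28 | S-methylsulfonium trifluoromethanesulfonate of 27 | O=C1O[C@@H]2/C=C(\COC(=O)CC(C)C)CC/C=C(/C)C(=O)C[S+](C)CC1=C2.[O-]S(=O)(=O)C(F)(F)F | intermediate
29 | sulfonium ylide of 28 (carbanion at C9) | O=C1O[C@@H]2/C=C(\COC(=O)CC(C)C)CC/C=C(/C)C(=O)[CH-][S+](C)CC1=C2 | intermediate
30 | 9-(methylsulfanyl)-8-oxo ten-membered cis-fused α-methylene lactone, 1R,10R, C2=C3 ring-trans, 6Z (C9 epimer mixture expected; 9S epimer drawn) | C=C1C(=O)O[C@@H]2/C=C(\COC(=O)CC(C)C)CC/C=C(/C)C(=O)[C@@H](SC)[C@H]12 | intermediate
31 | 8-oxo ten-membered cis-fused α-methylene lactone, 1R,10R, C2=C3 ring-trans, 6Z, C15 isovalerate | C=C1C(=O)O[C@@H]2/C=C(\COC(=O)CC(C)C)CC/C=C(/C)C(=O)C[C@H]12 | intermediate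
32 | (1R,8S,10R)-8-hydroxy ten-membered cis-fused α-methylene lactone, C15 isovalerate | C=C1C(=O)O[C@@H]2/C=C(\COC(=O)CC(C)C)CC/C=C(/C)[C@@H](O)C[C@H]12 | intermediate
33 | CNP0398030.1: (1R,8S,10R)-8-acetoxy ten-membered cis-fused α-methylene lactone, C15 isovalerate, C2=C3 ring-trans, 6Z | C=C1C(=O)O[C@@H]2/C=C(\COC(=O)CC(C)C)CC/C=C(/C)[C@@H](OC(C)=O)C[C@H]12 | target

**Step count**

Total steps: 20. Longest linear sequence: 19 steps (3 → 33 through steps 2–20; step 1 is a one-step side branch joining at step 3).

**Steps most likely to fail**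

1. Step 17 (key step). What may go wrong: proton loss at C1 followed by 1,4-elimination of the sulfonium group, or delivery of C9 to the face of C10 anti to C2, giving the trans ring fusion.

2. Step 16. What may go wrong: deprotonation of the butenolide γ-position C1 during the basic release of the thiolate (loss of configuration or double-bond migration), attack of sulfur at C10 instead of C13, or intermolecular alkylation. Fallback (the two ring closures in reverse order): setting out from acrylate 24, the same K2CO3, MeOH/THF high-dilution treatment would unmask the thiol before any butenolide exists. The thiolate would alkylate the 2-(bromomethyl)acrylate, for which direct and allylic displacement give the same product and no acidic γ-hydrogen is present, to give the fourteen-membered thia-macrolactone F1. Ring-closing metathesis of F1 (second-generation Hoveyda–Grubbs catalyst, toluene, 80 °C) between the C1 vinyl group and the acrylate methylene would then form the butenolide and come back to the route at sulfide 27.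

3. Step 6. What may go wrong: weak facial discrimination because both flanks of the ketone are alkenyl groups, and competing conjugate reduction of the vinyl ketone. Fallback (an alkynyl ketone in place of the vinyl ketone): setting out from Weinreb amide 9, lithium (trimethylsilyl)acetylide in THF at −78 °C should give the silyl ynone F2. Noyori transfer hydrogenation with RuCl[(R,R)-TsDPEN](p-cymene) in i-PrOH, in which the alkyne takes the place of the aryl group of an aryl ketone, is expected to give the (R)-propargylic alcohol F3, which has the same spatial arrangement as 12. K2CO3 in MeOH at 0 °C would remove the C-silyl group to give the terminal alkyne F4. Semihydrogenation (H2, Lindlar catalyst, that is Pd/CaCO3 poisoned with Pb(OAc)2, quinoline) brings the route back at carbinol 12.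

**Further compounds**

F1 | step 16 | fourteen-membered thia-macrolactone: (S)-C1 carries the vinyl group; ring C1–O–C12(=O)–C11(=CH2)–C13H2–S–C9H2–C8(=O)–C7(CH3)=C6–C5–C4–C3(C15H2O-isovaleryl)=C2 | C=C[C@H](OC(=O)C(=C)C1)/C=C(\COC(=O)CC(C)C)CC/C=C(/C)C(=O)CS1
F2 | step 6 | (4Z)-5-{[(tert-butyldimethylsilyl)oxy]methyl}-8-[(triethylsilyl)oxy]-1-(trimethylsilyl)oct-4-en-1-yn-3-one | C[Si](C)(C)C#CC(=O)/C=C(\CO[Si](C)(C)C(C)(C)C)CCCO[Si](CC)(CC)CC
F3 | step 6 | (3R,4Z)-5-{[(tert-butyldimethylsilyl)oxy]methyl}-8-[(triethylsilyl)oxy]-1-(trimethylsilyl)oct-4-en-1-yn-3-ol | C[Si](C)(C)C#C[C@H](O)/C=C(\CO[Si](C)(C)C(C)(C)C)CCCO[Si](CC)(CC)CC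
F4 | step 6 | (3R,4Z)-5-{[(tert-butyldimethylsilyl)oxy]methyl}-8-[(triethylsilyl)oxy]oct-4-en-1-yn-3-ol | C#C[C@H](O)/C=C(\CO[Si](C)(C)C(C)(C)C)CCCO[Si](CC)(CC)CC
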